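## Retrosynthetic overview

- **Structural feature used:** counted from the carbon bonded to C4, flavan ring A reads C4a, C5‑OMe, C6‑H, C7‑OH, C8‑OMe, C8a‑O1. The chalcone ring reads C3', C4'‑OMe, C5'‑H, C6'‑OH, C1'‑acyl, C2'‑OH. The two patterns differ only at C8/C1', so both rings come from one arene, 2',6'-dihydroxy-4'-methoxyacetophenone, with an acetyl group standing in for the C8 oxygen.
- **Late disconnections:** the benzyl ethers, the enone C=C (Claisen–Schmidt), and C8–OMe from C8‑acetyl (Baeyer–Villiger carbon‑to‑oxygen exchange).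
- **Key disconnection:** retro‑oxa‑[4+2] of the pyran ring (bonds C3–C4 and O1–C2). This leads to styrene and an o‑quinone methide whose two aryl halves are constitutionally identical. C2 and C4 arise together, and the same event makes the two acetyl groups chemically different.
- **Origin of the quinone methide:** dehydrogenation of the methylene‑bridged dimer, made from two acetophenone molecules and formaldehyde. C4 is a one‑carbon linchpin that carries both C4–aryl bonds.
- **Ring order:** the pyran ring is the only ring formed (step 3). All four benzene rings are bought.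

Key step: step 3

Assumption: the sense of induction of the phosphoramide on quinone methide 6 cannot be derived with certainty. The route is written for the catalyst enantiomer that leads to the (2R,4R) series, as assigned by a test reaction.

## Route

Step 1
Reactants: 1 2',6'-dihydroxy-4'-methoxyacetophenone (2 molecules, used in excess); 2 formaldehyde (37% aq.)
Product: 3 bis(3-acetyl-2,4-dihydroxy-6-methoxyphenyl)methane
Conditions: aq. HCHO (0.4 equiv relative to 1), KOH, H2O/MeOH, 0 °C to rt; then 1 M HCl
Reagents that add atoms: none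
Why: Hydroxymethylation of the phenoxide at C3 (C3 and C5 are equivalent and are the only free ring positions), loss of hydroxide to an o‑quinone methide and Michael addition of a second phenoxide is the classical formaldehyde coupling of acylphloroglucinols, and the excess of 1 holds back further bridging.

Step 2
Reactants: 3 bis(3-acetyl-2,4-dihydroxy-6-methoxyphenyl)methane
Product: 4 bis[3-acetyl-4-(benzyloxy)-2-hydroxy-6-methoxyphenyl]methane
Conditions: BnBr (2.1 equiv), K2CO3 (2.2 equiv), acetone, reflux
Reagents that add atoms: benzyl bromide, BrCc1ccccc1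
Why: Williamson etherification under weak base alkylates only one of the two OH groups flanking each acetyl, namely the unhindered one para to the bridge, because the other is flanked by the diarylmethane carbon and stays locked in the hydrogen bond to C=O.

Step 3
Reactants: 4 bis[3-acetyl-4-(benzyloxy)-2-hydroxy-6-methoxyphenyl]methane; 5 styrene
Product: 7 (2R,4R)-8-acetyl-4-[3-acetyl-4-(benzyloxy)-2-hydroxy-6-methoxyphenyl]-7-(benzyloxy)-5-methoxy-2-phenylchroman (2,4-trans), via o-quinone methide 6 (not isolated)
Conditions: (i) DDQ (1.05 equiv), toluene, 0 °C to rt, filtration through Celite; (ii) 5 (5 equiv), 3,3'-bis(2,4,6-triisopropylphenyl)-H8-BINOL N-triflylphosphoramide (10 mol %, enantiomer giving 7), 4 Å MS, toluene, −20 °C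
Reagents that add atoms: none
Why: DDQ abstracts hydride from the CH2 group, which is activated by o‑OH, o‑OMe and p‑OBn on both rings, and loss of a phenolic proton gives o‑quinone methide 6, whose two tautomers are identical, so it does not matter which ring becomes the heterodiene and no protection of the second ortho‑OH is needed. The chiral acid protonates or hydrogen‑bonds the quinone methide carbonyl (its P=O can hold the free 2‑OH of the spectator ring), and styrene adds in an inverse‑demand, strongly asynchronous oxa‑[4+2] cycloaddition, CH2 terminus to C4 first and O1 to the developing benzylic carbon C2 second; the closest known reaction type is the chiral Brønsted acid catalysed [4+2] cycloaddition of aryl‑substituted o‑quinone methides with styrenes to 2,4‑diarylchromans. The pyran ring closes as a (4+2) annulation through C3–C4 and O1–C2 (at the stepwise limit, a 6‑endo capture of the C2 cation by the phenol oxygen), with rearomatisation of ring A as the driving force. C4 remains prochiral until O1–C2 forms, so both stereocentres are fixed in the same event, and the chiral counter‑anion sets the absolute sense by selecting one enantiotopic hydroxyaryl/face combination. The C5‑OMe group sets the relative sense: its peri strain puts the C4 aryl group in the Z (inside) position of 6, where the O–H···O=C contact also holds it, and pseudo‑axial in the half‑chair, while phenyl goes endo/equatorial, which corresponds to the 2,4‑trans isomer. Regiochemistry follows the polarisation of styrene, the indane [3+2] path and Friedel–Crafts self‑alkylation are shut off because every ortho position is substituted and a hexa‑ortho‑substituted triarylmethane is too congested, and the step strips the C8 acetyl of its hydrogen‑bond partner while the other acetyl keeps its own.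

Step 4
Reactants: 7 (2R,4R)-8-acetyl-4-[3-acetyl-4-(benzyloxy)-2-hydroxy-6-methoxyphenyl]-7-(benzyloxy)-5-methoxy-2-phenylchroman
Product: 8 (2R,4R)-4-[3-acetyl-4-(benzyloxy)-2-hydroxy-6-methoxyphenyl]-7-(benzyloxy)-5-methoxy-2-phenylchroman-8-yl acetate
Conditions: mCPBA (1.3 equiv), CH2Cl2, 0 °C to rt
Reagents that add atoms: mCPBA, O=C(OO)c1cccc(Cl)c1
Why: Baeyer–Villiger oxidation with migration of the electron‑rich aryl group should pick the C8 acetyl, which lies between O1 and OBn, is twisted out of conjugation and is not hydrogen bonded, whereas the other acetyl is a planar chelated 2‑hydroxyaryl ketone (a vinylogous acid) that resists neutral peracid; no stereocentre is touched.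

Step 5
Reactants: 8 (2R,4R)-4-[3-acetyl-4-(benzyloxy)-2-hydroxy-6-methoxyphenyl]-7-(benzyloxy)-5-methoxy-2-phenylchroman-8-yl acetate
Product: 10 1-{6-(benzyloxy)-3-[(2R,4R)-7-(benzyloxy)-5,8-dimethoxy-2-phenylchroman-4-yl]-2-hydroxy-4-methoxyphenyl}ethan-1-one, via C8 phenol 9 (not isolated)
Conditions: K2CO3 (2.5 equiv), MeOH/DMF, 0 °C to rt, Ar; then MeI (1.5 equiv), rt
Reagents that add atoms: methyl iodide, CI
Why: Transesterification frees the C8 phenol, the only non‑chelated phenoxide present, and Williamson methylation takes place there while the chelated and hindered 2‑OH of the pendant ring stays free.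

Step 6
Reactants: 10 1-{6-(benzyloxy)-3-[(2R,4R)-7-(benzyloxy)-5,8-dimethoxy-2-phenylchroman-4-yl]-2-hydroxy-4-methoxyphenyl}ethan-1-one; 11 benzaldehyde
Product: 12 (E)-1-{6-(benzyloxy)-3-[(2R,4R)-7-(benzyloxy)-5,8-dimethoxy-2-phenylchroman-4-yl]-2-hydroxy-4-methoxyphenyl}-3-phenylprop-2-en-1-one
Conditions: 11 (1.5 equiv), 50% aq. KOH, EtOH, rt; then 1 M HCl
Reagents that add atoms: none
Why: Claisen–Schmidt condensation of the single remaining methyl ketone with a non‑enolisable aldehyde and E1cB dehydration gives the E‑enone, as is routine for 2'-hydroxy-4',6'-dialkoxyacetophenones, and neither C2–H nor C4–H is acidic enough to epimerise.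

Step 7
Reactants: 12 di-O-benzyl derivative of the target
Product: 13 (E)-1-{2,6-dihydroxy-3-[(2R,4R)-7-hydroxy-5,8-dimethoxy-2-phenylchroman-4-yl]-4-methoxyphenyl}-3-phenylprop-2-en-1-one
Conditions: BCl3 (6 equiv), pentamethylbenzene (10 equiv), CH2Cl2, −78 °C; then aq. work-up
Reagents that add atoms: none
Why: Lewis acid cleavage of aryl benzyl ethers at −78 °C with pentamethylbenzene as a non‑basic benzyl cation scavenger spares the enone C=C (which hydrogenolysis would not), the three aryl methyl ethers and both stereocentres.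

## Compound list

| No. | Name | SMILES | Role |
|---|---|---|---|
| 1 | 2',6'-dihydroxy-4'-methoxyacetophenone | CC(=O)c1c(O)cc(OC)cc1O | starting material |
| 2 | formaldehyde | C=O | starting material |
| 3 | bis(3-acetyl-2,4-dihydroxy-6-methoxyphenyl)methane | COc1cc(O)c(C(C)=O)c(O)c1Cc1c(OC)cc(O)c(C(C)=O)c1O | intermediate |
| 4 | bis[3-acetyl-4-(benzyloxy)-2-hydroxy-6-methoxyphenyl]methane | COc1cc(OCc2ccccc2)c(C(C)=O)c(O)c1Cc1c(OC)cc(OCc2ccccc2)c(C(C)=O)c1O | intermediate |
| 5 | styrene | C=Cc1ccccc1 | starting material |
| 6 | (6Z)-2-acetyl-6-{[3-acetyl-4-(benzyloxy)-2-hydroxy-6-methoxyphenyl]methylidene}-3-(benzyloxy)-5-methoxycyclohexa-2,4-dien-1-one | O=C1C(C(C)=O)=C(OCc2ccccc2)C=C(OC)/C1=C/c1c(OC)cc(OCc2ccccc2)c(C(C)=O)c1O | intermediate |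
| 7 | (2R,4R)-8-acetyl-4-[3-acetyl-4-(benzyloxy)-2-hydroxy-6-methoxyphenyl]-7-(benzyloxy)-5-methoxy-2-phenylchroman | COc1cc(OCc2ccccc2)c(C(C)=O)c(O)c1[C@H]1C[C@H](c2ccccc2)Oc2c(C(C)=O)c(OCc3ccccc3)cc(OC)c21 | intermediate |
| 8 | (2R,4R)-4-[3-acetyl-4-(benzyloxy)-2-hydroxy-6-methoxyphenyl]-7-(benzyloxy)-5-methoxy-2-phenylchroman-8-yl acetate | COc1cc(OCc2ccccc2)c(C(C)=O)c(O)c1[C@H]1C[C@H](c2ccccc2)Oc2c(OC(C)=O)c(OCc3ccccc3)cc(OC)c21 | intermediate |
| 9 | (2R,4R)-4-[3-acetyl-4-(benzyloxy)-2-hydroxy-6-methoxyphenyl]-7-(benzyloxy)-5-methoxy-2-phenylchroman-8-ol | COc1cc(OCc2ccccc2)c(C(C)=O)c(O)c1[C@H]1C[C@H](c2ccccc2)Oc2c(O)c(OCc3ccccc3)cc(OC)c21 | intermediate |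
| 10 | 1-{6-(benzyloxy)-3-[(2R,4R)-7-(benzyloxy)-5,8-dimethoxy-2-phenylchroman-4-yl]-2-hydroxy-4-methoxyphenyl}ethan-1-one | COc1cc(OCc2ccccc2)c(C(C)=O)c(O)c1[C@H]1C[C@H](c2ccccc2)Oc2c(OC)c(OCc3ccccc3)cc(OC)c21 | intermediate |
| 11 | benzaldehyde | O=Cc1ccccc1 | starting material |
| 12 | di-O-benzyl derivative of the target | COc1cc(OCc2ccccc2)c(C(=O)/C=C/c2ccccc2)c(O)c1[C@H]1C[C@H](c2ccccc2)Oc2c(OC)c(OCc3ccccc3)cc(OC)c21 | intermediate |
| 13 | (E)-1-{2,6-dihydroxy-3-[(2R,4R)-7-hydroxy-5,8-dimethoxy-2-phenylchroman-4-yl]-4-methoxyphenyl}-3-phenylprop-2-en-1-one | COc1cc(O)c(C(=O)/C=C/c2ccccc2)c(O)c1[C@H]1C[C@H](c2ccccc2)Oc2c(OC)c(O)cc(OC)c21 | target |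

Total step count: 7. Longest linear sequence: 7.

## Steps most likely to fail

**Step 3.**
- What may go wrong:
  - Styrene may capture the strongly stabilised, tetra‑ortho‑substituted cation only slowly.
  - The C–O closure may discriminate poorly between the enantiotopic hydroxyaryl/face combinations.
  - Material may leak into the 2,4‑cis series.
  - Acid‑catalysed re‑opening at O1–C2 would erode both selectivities.
- Fallback: the two stereocentres are set one after the other by known reactions. It sets out from 4.
  - Quinone methide 6 is generated with DDQ as before. It is intercepted with 1-phenyl-1-(trimethylsilyloxy)ethene (cat. Sc(OTf)3, CH2Cl2, −40 °C, Mukaiyama–Michael addition) to give the achiral ketone 3,3-bis[3-acetyl-4-(benzyloxy)-2-hydroxy-6-methoxyphenyl]-1-phenylpropan-1-one F1.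
  - Noyori transfer hydrogenation (RuCl[(S,S)-TsDPEN](p-cymene), HCO2H/Et3N) should reduce only the unhindered phenyl ketone. The product is (1S)-3,3-bis[3-acetyl-4-(benzyloxy)-2-hydroxy-6-methoxyphenyl]-1-phenylpropan-1-ol F2.
  - An intramolecular Mitsunobu etherification (PPh3, DIAD, THF, high dilution) closes O1–C2 with inversion to (2R). The choice between the two diastereotopic hydroxyaryl groups, governed by the same C5‑OMe peri strain, sets C4.
  - The sequence comes back to the route at 7.

**Step 4.**
- What may go wrong: chemoselectivity between the two acetyl groups may be lost, or the peracid may oxidise the phenolic ring.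
- Fallback: the chelatable ketone is masked first. It sets out from 7.
  - BF3·OEt2 (CH2Cl2, rt) converts only the 2‑hydroxyaryl ketone into its difluoroboron chelate F3, because the C8 acetyl has no ortho‑OH.
  - Baeyer–Villiger oxidation with mCPBA then has a single free ketone to attack and gives the 8-acetoxy difluoroboron chelate F4.
  - K2CO3/MeOH removes the acetate and the chelate together. The sequence comes back at phenol 9, which is methylated as in step 5.

**Step 7.**
- What may go wrong:
  - The Lewis acid may remove the C8 methyl ether, which is flanked by two oxygens.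
  - The liberated 2',6'-dihydroxychalcone may cyclise to a flavanone.
  - The C4–aryl bond may undergo heterolysis.
- Fallback: the benzyl groups are removed before any alkene is present. It sets out from 10.
  - Hydrogenolysis (H2, Pd/C, EtOAc/MeOH) gives 1-{2,6-dihydroxy-3-[(2R,4R)-7-hydroxy-5,8-dimethoxy-2-phenylchroman-4-yl]-4-methoxyphenyl}ethan-1-one F5.
  - F5 is condensed directly with benzaldehyde 11 as its polyphenoxide (large excess of KOH, EtOH/H2O, rt, cold acidification). The sequence comes back at 13.

## Further compounds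

F1 | step 3 | 3,3-bis[3-acetyl-4-(benzyloxy)-2-hydroxy-6-methoxyphenyl]-1-phenylpropan-1-one | COc1cc(OCc2ccccc2)c(C(C)=O)c(O)c1C(CC(=O)c1ccccc1)c1c(OC)cc(OCc2ccccc2)c(C(C)=O)c1O
F2 | step 3 | (1S)-3,3-bis[3-acetyl-4-(benzyloxy)-2-hydroxy-6-methoxyphenyl]-1-phenylpropan-1-ol | COc1cc(OCc2ccccc2)c(C(C)=O)c(O)c1C(C[C@H](O)c1ccccc1)c1c(OC)cc(OCc2ccccc2)c(C(C)=O)c1O
F3 | step 4 | difluoroboron chelate of 7 (O–BF2–O=C bridge between the 2-OH and the acetyl of the pendant ring) | COc1cc(OCc2ccccc2)c2C(C)=[O+][B-](F)(F)Oc2c1[C@H]1C[C@H](c2ccccc2)Oc2c(C(C)=O)c(OCc3ccccc3)cc(OC)c21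
F4 | step 4 | 8-acetoxy difluoroboron chelate | COc1cc(OCc2ccccc2)c2C(C)=[O+][B-](F)(F)Oc2c1[C@H]1C[C@H](c2ccccc2)Oc2c(OC(C)=O)c(OCc3ccccc3)cc(OC)c21
F5 | step 7 | 1-{2,6-dihydroxy-3-[(2R,4R)-7-hydroxy-5,8-dimethoxy-2-phenylchroman-4-yl]-4-methoxyphenyl}ethan-1-one | COc1cc(O)c(C(C)=O)c(O)c1[C@H]1C[C@H](c2ccccc2)Oc2c(OC)c(O)cc(OC)c21
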